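**Retrosynthetic overview**
- Target ⇒ ester C–O bond: the free (1S,2S)-1,3-diol plus (Z)-3-ethylideneoxetan-2-one. Ring-opening O-acylation at the primary hydroxyl frees the CH2OH and carries the Z-alkene over unchanged, so no protecting groups are needed.
- (Z)-3-Ethylideneoxetan-2-one ⇒ (Z)-2-iodobut-2-en-1-ol + CO (Pd cyclocarbonylation) ⇒ crotonaldehyde.
- Diol ⇒ ester reduction and E-selective cross-metathesis with 3,4-dimethoxystyrene ⇒ anti-2-allyl-3-hydroxy ester.
- anti-Allyl hydroxy ester ⇒ Fráter–Seebach allylation of the (S)-β-hydroxy ester ⇒ asymmetric transfer hydrogenation of ethyl (4-methoxybenzoyl)acetate.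
- Rings: both arenes are bought; the only ring built is the oxetan-2-one (step 7), which is opened again in the last step.

Assumption: the SMILES defines the target, i.e. (2S,3S) in the propyl chain (OH and cinnamyl anti), an E-styrene, and a (2Z)-2-(hydroxymethyl)but-2-enoate (CH3 cis to the ester carbonyl); ethyl (4-methoxybenzoyl)acetate and 3,4-dimethoxystyrene are taken as catalogue chemicals.

**Route**

Step 1
Reactants: 1 ethyl 3-(4-methoxyphenyl)-3-oxopropanoate
Product: 2 ethyl (3S)-3-hydroxy-3-(4-methoxyphenyl)propanoate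
Conditions: RuCl(p-cymene)[(S,S)-TsDPEN] (1 mol%), HCO2H/Et3N 5:2, 35 °C
Reagents that add atoms: none
Why: Noyori asymmetric transfer hydrogenation of an aryl ketone; the (S,S)-catalyst delivers hydride through the CH/π-organised outer-sphere transition state to give the (S)-benzylic alcohol, as for acetophenones, and leaves the ester untouched.

Step 2
Reactants: 2 ethyl (3S)-3-hydroxy-3-(4-methoxyphenyl)propanoate; 3 allyl bromide
Product: 5 ethyl (2R,3S)-2-allyl-3-hydroxy-3-(4-methoxyphenyl)propanoate, via dilithium alkoxide-enolate 4 (not isolated)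
Conditions: LDA (2.2 equiv), THF, −78 → −20 °C; then 3 (1.5 equiv), DMPU, −78 → −10 °C; sat. aq. NH4Cl
Reagents that add atoms: none
Why: Fráter–Seebach alkylation; the lithium-chelated dianion is allylated on the enolate face opposite the aryl group, which sets C2 as (R) anti to the C3 hydroxyl (dr typically ≥10:1) while C3 is not touched.

Step 3
Reactants: 5 ethyl (2R,3S)-2-allyl-3-hydroxy-3-(4-methoxyphenyl)propanoate; 6 3,4-dimethoxystyrene
Product: 7 ethyl (2R,3S)-2-[(2E)-3-(3,4-dimethoxyphenyl)prop-2-en-1-yl]-3-hydroxy-3-(4-methoxyphenyl)propanoate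
Conditions: 6 (3 equiv), Hoveyda–Grubbs II (5 mol%), 1,4-benzoquinone (10 mol%), CH2Cl2, 40 °C
Reagents that add atoms: none
Why: Olefin cross-metathesis of a terminal alkene with excess styrene gives the thermodynamic E-styrene (>20:1), tolerates the free hydroxyl and ester, and does not involve the stereocentres; benzoquinone suppresses alkene migration.

Step 4
Reactants: 7 ethyl (2R,3S)-2-[(2E)-3-(3,4-dimethoxyphenyl)prop-2-en-1-yl]-3-hydroxy-3-(4-methoxyphenyl)propanoate
Product: 8 (1S,2S)-2-[(2E)-3-(3,4-dimethoxyphenyl)prop-2-en-1-yl]-1-(4-methoxyphenyl)propane-1,3-diol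
Conditions: LiAlH4 (1.5 equiv), THF, 0 °C → rt; Rochelle salt work-up
Reagents that add atoms: none
Why: Hydride reduction of the ester to the primary alcohol leaves the styrene and both stereocentres unchanged (the C2 descriptor changes from R to S only through CIP priorities).

Step 5
Reactants: 9 (E)-but-2-enal (crotonaldehyde)
Product: 10 (Z)-2-iodobut-2-enal
Conditions: I2 (1.5 equiv), K2CO3 (1.2 equiv), DMAP (20 mol%), THF/H2O 1:1, rt
Reagents that add atoms: iodine, II
Why: Baylis–Hillman-type α-iodination (DMAP conjugate addition, enolate iodination, E1cB loss of DMAP) gives the thermodynamic Z-isomer with CH3 cis to iodine.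

Step 6
Reactants: 10 (Z)-2-iodobut-2-enal
Product: 11 (Z)-2-iodobut-2-en-1-ol
Conditions: NaBH4, THF/H2O 9:1, 0 °C
Reagents that add atoms: none
Why: Borohydride 1,2-reduction of the enal leaves the vinyl iodide and its geometry intact.

Step 7
Reactants: 11 (Z)-2-iodobut-2-en-1-ol
Product: 12 (Z)-3-ethylideneoxetan-2-one
Conditions: Pd(OAc)2 (5 mol%), Xantphos (6 mol%), CO (1 atm), K2CO3 (1.5 equiv), 4 Å MS, toluene (0.03 M), 45 °C; filtered and used as a titrated toluene solution
Reagents that add atoms: carbon monoxide, [C-]#[O+]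
Why: Intramolecular Pd-catalysed alkoxycarbonylation (cyclocarbonylation) of a 2-haloallylic alcohol; oxidative addition and CO insertion retain the alkene geometry and the pendant alkoxide closes the four-membered ring by acyl C–O bond formation, so CH3 ends cis to the carbonyl.

Step 8
Reactants: 8 (1S,2S)-2-[(2E)-3-(3,4-dimethoxyphenyl)prop-2-en-1-yl]-1-(4-methoxyphenyl)propane-1,3-diol; 12 (Z)-3-ethylideneoxetan-2-one
Product: 13 (2S,3S)-2-[(2E)-3-(3,4-dimethoxyphenyl)prop-2-en-1-yl]-3-hydroxy-3-(4-methoxyphenyl)propyl (2Z)-2-(hydroxymethyl)but-2-enoate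
Conditions: Bu2SnO (10 mol%), 4 Å MS, toluene, 45 °C; 12 (1.1 equiv) added over 4 h
Reagents that add atoms: none
Why: Proposed new method: tin-gated acyl transfer from an α-alkylidene-β-lactone to a 1,3-diol, in which catalytic Bu2SnO binds only the 1,3-diol as a six-membered tin chelate whose primary O–Sn bond is the nucleophilic one, the Lewis-acidic tin coordinates the lactone carbonyl and the alkoxide inserts with acyl–O cleavage (coordination–insertion, driven by about 23 kcal/mol of ring strain), forming the ester C–O bond at the primary oxygen only, leaving the exocyclic C=C untouched so the Z geometry is carried over, and releasing the CH2OH as a tin alkoxide that is handed back to fresh diol by chelate-driven exchange so that product hydroxyls are not acylated and the lactone does not oligomerise; no stereocentre is touched and the neutral conditions spare the acid-labile 4-methoxybenzylic alcohol; the closest known reaction types are organotin-catalysed regioselective acylation of diols with acyl chlorides and coordination–insertion ring-opening of β-lactones by tin alkoxides.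

**Compound list**

1 | ethyl 3-(4-methoxyphenyl)-3-oxopropanoate | CCOC(=O)CC(=O)c1ccc(OC)cc1 | starting material
2 | ethyl (3S)-3-hydroxy-3-(4-methoxyphenyl)propanoate | CCOC(=O)C[C@H](O)c1ccc(OC)cc1 | intermediate
3 | allyl bromide (3-bromoprop-1-ene) | C=CCBr | starting material
4 | dilithium alkoxide-enolate of 2 (O,O-chelated dianion, 3S) | CCO/C([O-])=C/[C@H]([O-])c1ccc(OC)cc1.[Li+].[Li+] | intermediate
5 | ethyl (2R,3S)-2-allyl-3-hydroxy-3-(4-methoxyphenyl)propanoate | CCOC(=O)[C@H](CC=C)[C@H](O)c1ccc(OC)cc1 | intermediate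
6 | 3,4-dimethoxystyrene (4-ethenyl-1,2-dimethoxybenzene) | C=Cc1ccc(OC)c(OC)c1 | starting material
7 | ethyl (2R,3S)-2-[(2E)-3-(3,4-dimethoxyphenyl)prop-2-en-1-yl]-3-hydroxy-3-(4-methoxyphenyl)propanoate | CCOC(=O)[C@H](C/C=C/c1ccc(OC)c(OC)c1)[C@H](O)c1ccc(OC)cc1 | intermediate
8 | (1S,2S)-2-[(2E)-3-(3,4-dimethoxyphenyl)prop-2-en-1-yl]-1-(4-methoxyphenyl)propane-1,3-diol | OC[C@H](C/C=C/c1ccc(OC)c(OC)c1)[C@H](O)c1ccc(OC)cc1 | intermediate
9 | (E)-but-2-enal (crotonaldehyde) | C/C=C/C=O | starting material
10 | (Z)-2-iodobut-2-enal | C/C=C(\I)C=O | intermediate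
11 | (Z)-2-iodobut-2-en-1-ol | C/C=C(\I)CO | intermediate
12 | (Z)-3-ethylideneoxetan-2-one | C/C=C1/COC1=O | intermediate
13 | (2S,3S)-2-[(2E)-3-(3,4-dimethoxyphenyl)prop-2-en-1-yl]-3-hydroxy-3-(4-methoxyphenyl)propyl (2Z)-2-(hydroxymethyl)but-2-enoate | C/C=C(/CO)C(=O)OC[C@H](C/C=C/c1ccc(OC)c(OC)c1)[C@H](O)c1ccc(OC)cc1 | target

**Step count and risks**

Total step count: 8. Longest linear sequence: 5 (steps 1, 2, 3, 4, 8); the acyl-donor arm is steps 5, 6, 7, 8.

The three steps most likely to fail:

Step 8 (the proposed new ring-opening acylation). The risks are alkyl–O instead of acyl–O opening of the lactone, O-acylation of product hydroxyls, and low turnover of the tin catalyst. The fallback uses only known chemistry, sets out from 11 and 8, and comes back at 13. Alcohol 11 is silylated (TBSCl, imidazole, DMF) to (Z)-tert-butyl[(2-iodobut-2-en-1-yl)oxy]dimethylsilane F1. Pd-catalysed hydroxycarbonylation of F1 (Pd(OAc)2/dppf, CO 1 atm, K2CO3, DMF/H2O, 50 °C, then mild acidification) gives (2Z)-2-{[(tert-butyldimethylsilyl)oxy]methyl}but-2-enoic acid F2. F2 is esterified selectively with the primary hydroxyl of 8 through its Yamaguchi mixed anhydride (2,4,6-trichlorobenzoyl chloride, Et3N; then 8, catalytic DMAP, toluene, −20 °C, kept cold to avoid Z→E isomerisation) to give the silyl-protected ester F3. Buffered HF·pyridine in THF/pyridine at 0 °C then removes the silyl group to give 13.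

Step 7 (carbonylative closure of a four-membered lactone from a primary alcohol). The risks are intermolecular ester oligomers and iodide-induced opening of the lactone. The fallback sets out from 11 and comes back at 12. Pd-catalysed methoxycarbonylation in methanol (PdCl2(PPh3)2, CO 1 atm, K2CO3, MeOH, 40 °C) gives methyl (2Z)-2-(hydroxymethyl)but-2-enoate F4. Saponification (LiOH, THF/H2O, 0 °C) gives (2Z)-2-(hydroxymethyl)but-2-enoic acid F5, which is cyclised by carboxyl activation (benzenesulfonyl chloride, pyridine, 0 °C) to 12.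

Step 2 (Fráter–Seebach allylation of an electron-rich β-aryl aldolate). The risks are retro-aldol cleavage and eroded anti selectivity. The fallback sets out from 1 and 3, comes back at 5, and replaces steps 1 and 2. Keto ester 1 is C-allylated with 3 (K2CO3, acetone, rt) to racemic ethyl 2-allyl-3-(4-methoxyphenyl)-3-oxopropanoate F6. F6 is then reduced under dynamic kinetic resolution with an anti-selective ketoreductase picked from a screening panel (NADP+, iPrOH, pH 7 phosphate buffer, 30 °C); the α-centre racemises through the enol while the enzyme sets both centres of 5.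

**Further compounds**

F1 | step 8 | (Z)-tert-butyl[(2-iodobut-2-en-1-yl)oxy]dimethylsilane | C/C=C(\I)CO[Si](C)(C)C(C)(C)C
F2 | step 8 | (2Z)-2-{[(tert-butyldimethylsilyl)oxy]methyl}but-2-enoic acid | C/C=C(/CO[Si](C)(C)C(C)(C)C)C(=O)O
F3 | step 8 | (2S,3S)-2-[(2E)-3-(3,4-dimethoxyphenyl)prop-2-en-1-yl]-3-hydroxy-3-(4-methoxyphenyl)propyl (2Z)-2-{[(tert-butyldimethylsilyl)oxy]methyl}but-2-enoate | C/C=C(/CO[Si](C)(C)C(C)(C)C)C(=O)OC[C@H](C/C=C/c1ccc(OC)c(OC)c1)[C@H](O)c1ccc(OC)cc1
F4 | step 7 | methyl (2Z)-2-(hydroxymethyl)but-2-enoate | C/C=C(/CO)C(=O)OC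
F5 | step 7 | (2Z)-2-(hydroxymethyl)but-2-enoic acid | C/C=C(/CO)C(=O)O
F6 | step 2 | ethyl 2-allyl-3-(4-methoxyphenyl)-3-oxopropanoate (racemic) | CCOC(=O)C(CC=C)C(=O)c1ccc(OC)cc1
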